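**Retrosynthetic overview**

1. Locants: ring A = C1–C5 and C10 (C1 carries the angelate, C4 the methyl C15, C5 the methyl C14); ring B = C5–C10 (C6=C7, C8=O, C9=C10); C7 carries C11(C13)–C12O2Me.
2. Late disconnections: C1–O ester (angeloylation), C4–H (hydrogenation of a C4 methylene), C6=C7 (dehydrogenation), C7–C11 (alkylation of the C8 enolate with methyl (S)-lactate triflate; inversion gives 11S).
3. Feature used: C3, C4 and C15 are an isopropenyl group on quaternary C5, and C1 is a ketone carbon next to C2. Ring A is therefore cut at C2–C3 and closed by an oxidative radical 6-endo cyclisation of a β-keto ester on C10; an α-chlorine is added at C2 to block over-oxidation.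
4. The cyclisation precursor comes from 3-ethoxycyclohex-2-enone by α'-methylation, enantioselective α'-isopropenylation (sets C5), Stork–Danheiser addition of lithiated methyl propiolate, ketalisation and ynoate hydration.
5. Ring order: ring B is the starting cyclohexenone; ring A is formed second, in the key step.

Key step: step 7

Assumption: the antipode of the binaphthyl phosphine that gives (R)-4 in step 2 cannot be predicted with confidence and is fixed by a first run with both antipodes.

**Route**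

Step 1
Reactants: 1 3-ethoxycyclohex-2-en-1-one
Product: 2 (±)-3-ethoxy-6-methylcyclohex-2-en-1-one
Conditions: LDA, THF, −78 °C; MeI, −78 → 0 °C
Reagents that add atoms: iodomethane, CI
Why: Kinetic deprotonation of the vinylogous ester takes place at the α'-carbon (Stork–Danheiser alkylation) and the lithium enolate is methylated by SN2; the centre is racemic here and becomes quaternary in step 2.

Step 2
Reactants: 2 (±)-3-ethoxy-6-methylcyclohex-2-en-1-one; 3 2-bromopropene
Product: 4 (R)-3-ethoxy-6-methyl-6-(prop-1-en-2-yl)cyclohex-2-en-1-one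
Conditions: NaHMDS, toluene–THF, −78 °C; then Pd2(dba)3 (cat.), (S)-2-(dicyclohexylphosphino)-2'-(dimethylamino)-1,1'-binaphthyl (cat.; antipode as stated in the assumption), 3, −78 °C → rt
Reagents that add atoms: none
Why: Palladium-catalysed enantioselective α-vinylation of a ketone enolate: oxidative addition of 3 to zerovalent palladium, transmetalation by the preformed α'-enolate (the other α-carbon is vinylic, as in the enaminone-blocked α-methyl ketones on which this reaction is established) and reductive elimination in the chiral monophosphine complex should set quaternary C5 under ligand control.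

Step 3
Reactants: 4 (R)-3-ethoxy-6-methyl-6-(prop-1-en-2-yl)cyclohex-2-en-1-one; 5 methyl propiolate
Product: 7 methyl 3-[(6R)-6-methyl-3-oxo-6-(prop-1-en-2-yl)cyclohex-1-en-1-yl]prop-2-ynoate, via propargylic alcohol 6 (not isolated)
Conditions: 5, LDA, THF, −78 °C; CeCl3, −78 °C; then 4, −78 °C; 1 M HCl, THF, 0 °C → rt
Reagents that add atoms: water, O
Why: Stork–Danheiser transposition: 1,2-addition of the cerium-modified lithium acetylide to the hindered vinylogous ester carbonyl, then acid hydrolysis of the enol ether and loss of water, should give the 3-alkynyl enone in which the former carbonyl carbon is C10 and the former ethoxy carbon is the C8 ketone; C5 is not touched.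

Step 4
Reactants: 7 methyl 3-[(6R)-6-methyl-3-oxo-6-(prop-1-en-2-yl)cyclohex-1-en-1-yl]prop-2-ynoate
Product: 8 methyl 3-[(8R)-8-methyl-8-(prop-1-en-2-yl)-1,4-dioxaspiro[4.5]dec-6-en-7-yl]prop-2-ynoate
Conditions: TMSOCH2CH2OTMS, TMSOTf (cat.), CH2Cl2, −78 → −20 °C
Reagents that add atoms: 1,2-bis(trimethylsilyloxy)ethane, C[Si](C)(C)OCCO[Si](C)(C)C
Why: Silyl-transfer ketalisation under TMSOTf catalysis converts the enone carbonyl into the dioxolane at low temperature without acid strong enough to touch the ynoate; the C9=C10 bond cannot migrate because C5 is quaternary.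

Step 5
Reactants: 8 methyl 3-[(8R)-8-methyl-8-(prop-1-en-2-yl)-1,4-dioxaspiro[4.5]dec-6-en-7-yl]prop-2-ynoate
Product: 10 methyl 3-[(8R)-8-methyl-8-(prop-1-en-2-yl)-1,4-dioxaspiro[4.5]dec-6-en-7-yl]-3-oxopropanoate, via morpholine enamino ester 9 (not isolated)
Conditions: morpholine, THF, 0 °C → rt; then AcOH–NaOAc buffer (pH 4–5), H2O–THF, rt
Reagents that add atoms: water, O
Why: Conjugate addition of the secondary amine to the ynoate at its β-carbon C1, then C-protonation and hydrolysis of the weakly donating morpholine enamine, should give the β-keto ester with the ketone on the ring-bound carbon; the C8 dioxolane should survive because its ionisation is retarded by the electron-poor C9=C10 bond.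

Step 6
Reactants: 10 methyl 3-[(8R)-8-methyl-8-(prop-1-en-2-yl)-1,4-dioxaspiro[4.5]dec-6-en-7-yl]-3-oxopropanoate
Product: 11 methyl 2-chloro-3-[(8R)-8-methyl-8-(prop-1-en-2-yl)-1,4-dioxaspiro[4.5]dec-6-en-7-yl]-3-oxopropanoate (C2 epimers)
Conditions: NCS (1.0 equiv), Mg(ClO4)2 (cat.), EtOAc, 0 °C → rt
Reagents that add atoms: N-chlorosuccinimide, O=C1CCC(=O)N1Cl
Why: Electrophilic α-chlorination of the magnesium-chelated β-keto ester enol, which is far more nucleophilic than the isopropenyl group; the chlorine is a blocking group, so that the cyclised product of step 7 has no α-hydrogen and cannot be oxidised further.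

Step 7
Reactants: 11 methyl 2-chloro-3-[(8R)-8-methyl-8-(prop-1-en-2-yl)-1,4-dioxaspiro[4.5]dec-6-en-7-yl]-3-oxopropanoate
Product: 12 methyl (4a'R)-7'-chloro-4a'-methyl-5'-methylidene-8'-oxo-3',4',4a',5',6',7'-hexahydro-8'H-spiro[1,3-dioxolane-2,2'-naphthalene]-7'-carboxylate (C7' epimers; C7' is C2 of the skeleton)
Conditions: Mn(OAc)3·2H2O (2.2 equiv), Cu(OAc)2·H2O (1 equiv), degassed AcOH (KOAc-buffered), 25–40 °C
Reagents that add atoms: none
Why: Mn(OAc)3 forms the trivalent manganese enolate of the α-chloro β-keto ester and one-electron oxidation gives the electrophilic C2 radical, which adds to the unsubstituted terminus C3 of the isopropenyl group; the resulting tertiary C4 radical is oxidised by divalent copper and loses a β-hydrogen, which should give mainly the C4 exocyclic methylene. The closest known reaction type is the manganese triacetate and copper diacetate oxidative free-radical cyclisation of unsaturated α-chloro β-keto esters onto 1,1-disubstituted alkenes. Ring A closes in the 6-endo-trig mode through the new C2–C3 bond. C2 forms as a mixture of epimers that is erased in steps 8 and 9, and C5 is not touched, so no stereocentre of the target is set here. The step needs 6-endo over 5-exo closure; this is secured by the 1,1-disubstituted alkene (attack at C3 gives a tertiary radical, whereas 5-exo attack would build a quaternary carbon next to quaternary C5 and leave a primary radical) and by the ketone lying inside the forming ring. The chlorine removes the α-hydrogen through which an unblocked product would be oxidised further.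

Step 8
Reactants: 12 methyl (4a'R)-7'-chloro-4a'-methyl-5'-methylidene-8'-oxo-3',4',4a',5',6',7'-hexahydro-8'H-spiro[1,3-dioxolane-2,2'-naphthalene]-7'-carboxylate
Product: 13 methyl (4a'R)-4a'-methyl-5'-methylidene-8'-oxo-3',4',4a',5',6',7'-hexahydro-8'H-spiro[1,3-dioxolane-2,2'-naphthalene]-7'-carboxylate (C7' epimers and enol)
Conditions: Zn dust, AcOH, THF, 0 °C
Reagents that add atoms: none
Why: Reductive dechlorination of the doubly activated C–Cl bond by zinc (two-electron reduction to the zinc enolate, then protonation) should be much faster than any reduction of the enone or of the γ-ketal.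

Step 9
Reactants: 13 methyl (4a'R)-4a'-methyl-5'-methylidene-8'-oxo-3',4',4a',5',6',7'-hexahydro-8'H-spiro[1,3-dioxolane-2,2'-naphthalene]-7'-carboxylate
Product: 14 (4a'R)-4a'-methyl-5'-methylidene-3',4',4a',5',6',7'-hexahydro-8'H-spiro[1,3-dioxolane-2,2'-naphthalen]-8'-one
Conditions: LiCl, H2O, DMSO, 140 °C
Reagents that add atoms: none
Why: Krapcho dealkoxycarbonylation: chloride demethylates the ester by SN2 and the β-keto carboxylate loses CO2; the neutral conditions spare the dioxolane and the exocyclic alkene.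

Step 10
Reactants: 14 (4a'R)-4a'-methyl-5'-methylidene-3',4',4a',5',6',7'-hexahydro-8'H-spiro[1,3-dioxolane-2,2'-naphthalen]-8'-one
Product: 15 (4a'R,8'R)-4a'-methyl-5'-methylidene-4',4a',5',6',7',8'-hexahydro-3'H-spiro[1,3-dioxolane-2,2'-naphthalen]-8'-ol
Conditions: (S)-Me-CBS oxazaborolidine (0.3 equiv), catecholborane, toluene, −78 °C
Reagents that add atoms: none
Why: Corey–Bakshi–Shibata reduction: the catalyst binds the C1 carbonyl anti to the larger, α-branched alkenyl substituent C10 and delivers hydride to the face that gives the 1R alcohol (C1–O cis to C14), the face also left open when C14 is axial; catecholborane at −78 °C reduces the enone 1,2 and does not hydroborate the C4 methylene.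

Step 11
Reactants: 15 (4a'R,8'R)-4a'-methyl-5'-methylidene-4',4a',5',6',7',8'-hexahydro-3'H-spiro[1,3-dioxolane-2,2'-naphthalen]-8'-ol
Product: 16 tert-butyl(dimethyl){[(4a'R,8'R)-4a'-methyl-5'-methylidene-4',4a',5',6',7',8'-hexahydro-3'H-spiro[1,3-dioxolane-2,2'-naphthalen]-8'-yl]oxy}silane
Conditions: TBSOTf, 2,6-lutidine, CH2Cl2, −78 → 0 °C
Reagents that add atoms: tert-butyldimethylsilyl triflate, CC(C)(C)[Si](C)(C)OS(=O)(=O)C(F)(F)F
Why: O-silylation of the hindered secondary allylic alcohol with the silyl triflate and a hindered base; the C–O bond is not broken, so C1 keeps its configuration.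

Step 12
Reactants: 16 tert-butyl(dimethyl){[(4a'R,8'R)-4a'-methyl-5'-methylidene-4',4a',5',6',7',8'-hexahydro-3'H-spiro[1,3-dioxolane-2,2'-naphthalen]-8'-yl]oxy}silane
Product: 17 (4aR,8R)-8-{[tert-butyl(dimethyl)silyl]oxy}-4a-methyl-5-methylidene-4,4a,5,6,7,8-hexahydronaphthalen-2(3H)-one
Conditions: PPTS, acetone–H2O (9:1), 50 °C
Reagents that add atoms: water, O
Why: Mild acid-catalysed hydrolysis of the dioxolane frees the C8 enone, while the secondary TBS ether and the 1,1-disubstituted alkene tolerate pyridinium-level acidity.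

Step 13
Reactants: 18 methyl (S)-lactate
Product: 19 methyl (2S)-2-{[(trifluoromethyl)sulfonyl]oxy}propanoate
Conditions: Tf2O, 2,6-lutidine, CH2Cl2, −78 → 0 °C; used at once
Reagents that add atoms: triflic anhydride, O=S(=O)(OS(=O)(=O)C(F)(F)F)C(F)(F)F
Why: O-sulfonylation of the alcohol leaves the C–O bond intact, so the triflate keeps the S configuration of the lactate.

Step 14
Reactants: 17 (4aR,8R)-8-{[tert-butyl(dimethyl)silyl]oxy}-4a-methyl-5-methylidene-4,4a,5,6,7,8-hexahydronaphthalen-2(3H)-one; 19 methyl (2S)-2-{[(trifluoromethyl)sulfonyl]oxy}propanoate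
Product: 20 methyl (2S)-2-[(5R,8aR)-5-{[tert-butyl(dimethyl)silyl]oxy}-8a-methyl-8-methylidene-3-oxo-1,2,3,5,6,7,8,8a-octahydronaphthalen-2-yl]propanoate (epimers at ring C2, which is C7 of the skeleton)
Conditions: LDA (1.05 equiv), THF, −78 °C; then 19, −78 → −40 °C
Reagents that add atoms: none
Why: Kinetic α'-deprotonation of the enone at C7 gives the cross-conjugated lithium dienolate, which is alkylated by the α-triflyloxy ester in an SN2 reaction with inversion at the lactate carbon; the S triflate becomes 11S (the descriptor is kept because the priorities change), and C7 forms as a mixture that becomes sp2 in step 15.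

Step 15
Reactants: 20 methyl (2S)-2-[(5R,8aR)-5-{[tert-butyl(dimethyl)silyl]oxy}-8a-methyl-8-methylidene-3-oxo-1,2,3,5,6,7,8,8a-octahydronaphthalen-2-yl]propanoate
Product: 21 methyl (2S)-2-[(5R,8aR)-5-{[tert-butyl(dimethyl)silyl]oxy}-8a-methyl-8-methylidene-3-oxo-3,5,6,7,8,8a-hexahydronaphthalen-2-yl]propanoate
Conditions: DDQ, 1,4-dioxane, reflux
Reagents that add atoms: none
Why: Quinone dehydrogenation of an enone to the cross-conjugated dienone: under neutral conditions the kinetic C7 enol forms and DDQ should abstract hydride from C6, not from C11–H (positive charge there would sit next to the ester) nor from C1–H (allylic to an electron-poor alkene); C11 is not enolised.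

Step 16
Reactants: 21 methyl (2S)-2-[(5R,8aR)-5-{[tert-butyl(dimethyl)silyl]oxy}-8a-methyl-8-methylidene-3-oxo-3,5,6,7,8,8a-hexahydronaphthalen-2-yl]propanoate
Product: 22 methyl (2S)-2-[(5R,8S,8aS)-5-{[tert-butyl(dimethyl)silyl]oxy}-8,8a-dimethyl-3-oxo-3,5,6,7,8,8a-hexahydronaphthalen-2-yl]propanoate
Conditions: H2 (1 atm), RhCl(PPh3)3 (cat.), benzene–EtOH, rt
Reagents that add atoms: none
Why: Homogeneous hydrogenation with RhCl(PPh3)3 reduces only the isolated 1,1-disubstituted C4 methylene (both dienone alkenes are trisubstituted and conjugated); with ring B now planar, C14 is locked axial on ring A and, together with the axial C1 silyloxy group, screens one face, so syn addition of H2 from the other face should place C15 cis to C14 (4S).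

Step 17
Reactants: 22 methyl (2S)-2-[(5R,8S,8aS)-5-{[tert-butyl(dimethyl)silyl]oxy}-8,8a-dimethyl-3-oxo-3,5,6,7,8,8a-hexahydronaphthalen-2-yl]propanoate
Product: 23 methyl (2S)-2-[(5R,8S,8aS)-5-hydroxy-8,8a-dimethyl-3-oxo-3,5,6,7,8,8a-hexahydronaphthalen-2-yl]propanoate
Conditions: HF·pyridine, THF–pyridine, 0 °C → rt
Reagents that add atoms: none
Why: Fluoride-induced Si–O cleavage under mildly acidic conditions, chosen over basic fluoride so that C11 (α to the ester and allylic) is not epimerised.

Step 18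
Reactants: 23 methyl (2S)-2-[(5R,8S,8aS)-5-hydroxy-8,8a-dimethyl-3-oxo-3,5,6,7,8,8a-hexahydronaphthalen-2-yl]propanoate; 24 angelic acid
Product: 26 (1R,4S,4aS)-6-[(2S)-1-methoxy-1-oxopropan-2-yl]-4,4a-dimethyl-7-oxo-1,2,3,4,4a,7-hexahydronaphthalen-1-yl (2Z)-2-methylbut-2-enoate (target), via mixed anhydride 25 (not isolated)
Conditions: 24, 2,4,6-trichlorobenzoyl chloride, Et3N, toluene, rt, filtration; then 23, toluene, 80 °C (no DMAP)
Reagents that add atoms: none
Why: Yamaguchi-type mixed-anhydride esterification: the alcohol attacks the less hindered angeloyl carbonyl of the 2,4,6-trichlorobenzoic mixed anhydride, and leaving out the nucleophilic catalyst avoids Z to E isomerisation to the tiglate; the C1–O bond is not broken, so C1 stays R.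

**Compound list**

1 | 3-ethoxycyclohex-2-en-1-one | CCOC1=CC(=O)CCC1 | starting material
2 | (±)-3-ethoxy-6-methylcyclohex-2-en-1-one | CCOC1=CC(=O)C(C)CC1 | intermediate
3 | 2-bromopropene | CC(Br)=C | starting material
4 | (R)-3-ethoxy-6-methyl-6-(prop-1-en-2-yl)cyclohex-2-en-1-one | CCOC1=CC(=O)[C@@](C)(C(C)=C)CC1 | intermediate
5 | methyl propiolate | C#CC(=O)OC | starting material
6 | methyl 3-[(6R)-3-ethoxy-1-hydroxy-6-methyl-6-(prop-1-en-2-yl)cyclohex-2-en-1-yl]prop-2-ynoate (C1 epimers) | CCOC1=CC(O)(C#CC(=O)OC)[C@@](C)(C(C)=C)CC1 | intermediate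
7 | methyl 3-[(6R)-6-methyl-3-oxo-6-(prop-1-en-2-yl)cyclohex-1-en-1-yl]prop-2-ynoate | COC(=O)C#CC1=CC(=O)CC[C@]1(C)C(C)=C | intermediate
8 | methyl 3-[(8R)-8-methyl-8-(prop-1-en-2-yl)-1,4-dioxaspiro[4.5]dec-6-en-7-yl]prop-2-ynoate | COC(=O)C#CC1=CC2(OCCO2)CC[C@]1(C)C(C)=C | intermediate
9 | methyl 3-[(8R)-8-methyl-8-(prop-1-en-2-yl)-1,4-dioxaspiro[4.5]dec-6-en-7-yl]-3-(morpholin-4-yl)prop-2-enoate | COC(=O)C=C(N1CCOCC1)C1=CC2(OCCO2)CC[C@]1(C)C(C)=C | intermediate
10 | methyl 3-[(8R)-8-methyl-8-(prop-1-en-2-yl)-1,4-dioxaspiro[4.5]dec-6-en-7-yl]-3-oxopropanoate | COC(=O)CC(=O)C1=CC2(OCCO2)CC[C@]1(C)C(C)=C | intermediate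
11 | methyl 2-chloro-3-[(8R)-8-methyl-8-(prop-1-en-2-yl)-1,4-dioxaspiro[4.5]dec-6-en-7-yl]-3-oxopropanoate (C2 epimers) | COC(=O)C(Cl)C(=O)C1=CC2(OCCO2)CC[C@]1(C)C(C)=C | intermediate
12 | methyl (4a'R)-7'-chloro-4a'-methyl-5'-methylidene-8'-oxo-3',4',4a',5',6',7'-hexahydro-8'H-spiro[1,3-dioxolane-2,2'-naphthalene]-7'-carboxylate (C7' epimers) | COC(=O)C1(Cl)CC(=C)[C@@]2(C)CCC3(OCCO3)C=C2C1=O | intermediate
13 | methyl (4a'R)-4a'-methyl-5'-methylidene-8'-oxo-3',4',4a',5',6',7'-hexahydro-8'H-spiro[1,3-dioxolane-2,2'-naphthalene]-7'-carboxylate (C7' epimers) | COC(=O)C1CC(=C)[C@@]2(C)CCC3(OCCO3)C=C2C1=O | intermediate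
14 | (4a'R)-4a'-methyl-5'-methylidene-3',4',4a',5',6',7'-hexahydro-8'H-spiro[1,3-dioxolane-2,2'-naphthalen]-8'-one | O=C1CCC(=C)[C@@]2(C)CCC3(OCCO3)C=C12 | intermediate
15 | (4a'R,8'R)-4a'-methyl-5'-methylidene-4',4a',5',6',7',8'-hexahydro-3'H-spiro[1,3-dioxolane-2,2'-naphthalen]-8'-ol | O[C@@H]1CCC(=C)[C@@]2(C)CCC3(OCCO3)C=C12 | intermediate
16 | tert-butyl(dimethyl){[(4a'R,8'R)-4a'-methyl-5'-methylidene-4',4a',5',6',7',8'-hexahydro-3'H-spiro[1,3-dioxolane-2,2'-naphthalen]-8'-yl]oxy}silane | CC(C)(C)[Si](C)(C)O[C@@H]1CCC(=C)[C@@]2(C)CCC3(OCCO3)C=C12 | intermediate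
17 | (4aR,8R)-8-{[tert-butyl(dimethyl)silyl]oxy}-4a-methyl-5-methylidene-4,4a,5,6,7,8-hexahydronaphthalen-2(3H)-one | CC(C)(C)[Si](C)(C)O[C@@H]1CCC(=C)[C@@]2(C)CCC(=O)C=C12 | intermediate
18 | methyl (S)-lactate | C[C@H](O)C(=O)OC | starting material
19 | methyl (2S)-2-{[(trifluoromethyl)sulfonyl]oxy}propanoate | C[C@H](OS(=O)(=O)C(F)(F)F)C(=O)OC | intermediate
20 | methyl (2S)-2-[(5R,8aR)-5-{[tert-butyl(dimethyl)silyl]oxy}-8a-methyl-8-methylidene-3-oxo-1,2,3,5,6,7,8,8a-octahydronaphthalen-2-yl]propanoate (ring C2 epimers) | CC(C)(C)[Si](C)(C)O[C@@H]1CCC(=C)[C@@]2(C)CC([C@H](C)C(=O)OC)C(=O)C=C12 | intermediate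
21 | methyl (2S)-2-[(5R,8aR)-5-{[tert-butyl(dimethyl)silyl]oxy}-8a-methyl-8-methylidene-3-oxo-3,5,6,7,8,8a-hexahydronaphthalen-2-yl]propanoate | CC(C)(C)[Si](C)(C)O[C@@H]1CCC(=C)[C@@]2(C)C=C([C@H](C)C(=O)OC)C(=O)C=C12 | intermediate
22 | methyl (2S)-2-[(5R,8S,8aS)-5-{[tert-butyl(dimethyl)silyl]oxy}-8,8a-dimethyl-3-oxo-3,5,6,7,8,8a-hexahydronaphthalen-2-yl]propanoate | CC(C)(C)[Si](C)(C)O[C@@H]1CC[C@H](C)[C@@]2(C)C=C([C@H](C)C(=O)OC)C(=O)C=C12 | intermediate
23 | methyl (2S)-2-[(5R,8S,8aS)-5-hydroxy-8,8a-dimethyl-3-oxo-3,5,6,7,8,8a-hexahydronaphthalen-2-yl]propanoate | O[C@@H]1CC[C@H](C)[C@@]2(C)C=C([C@H](C)C(=O)OC)C(=O)C=C12 | intermediate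
24 | angelic acid, (2Z)-2-methylbut-2-enoic acid | C/C=C(/C)C(=O)O | starting material
25 | (2Z)-2-methylbut-2-enoic 2,4,6-trichlorobenzoic anhydride | C/C=C(/C)C(=O)OC(=O)c1c(Cl)cc(Cl)cc1Cl | intermediate
26 | (1R,4S,4aS)-6-[(2S)-1-methoxy-1-oxopropan-2-yl]-4,4a-dimethyl-7-oxo-1,2,3,4,4a,7-hexahydronaphthalen-1-yl (2Z)-2-methylbut-2-enoate | C/C=C(/C)C(=O)O[C@@H]1CC[C@H](C)[C@@]2(C)C=C([C@H](C)C(=O)OC)C(=O)C=C12 | target

**Step count**

Total: 18 steps. Longest linear sequence: 17 steps (steps 1–12 and 14–18); step 13 is a one-step side branch.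

**Steps most likely to fail**

Step 7 (key cyclisation). The radical may close 5-exo in part, the manganese enolate may be oxidised only slowly, or the tertiary C4 radical may be captured by acetate or by the ester carbonyl instead of losing a proton; the dioxolane may also be eroded in warm acetic acid. The fallback sets out from 10 and returns at 13. Compound 10 is iodinated (NIS, Mg(ClO4)2 cat.) to methyl 2-iodo-3-[(8R)-8-methyl-8-(prop-1-en-2-yl)-1,4-dioxaspiro[4.5]dec-6-en-7-yl]-3-oxopropanoate F1. Iodine atom-transfer radical cyclisation ((Bu3Sn)2 cat., visible light, benzene) should then close the same C2–C3 bond 6-endo under non-oxidising chain conditions to the tertiary iodide methyl (4a'S)-5'-iodo-4a',5'-dimethyl-8'-oxo-3',4',4a',5',6',7'-hexahydro-8'H-spiro[1,3-dioxolane-2,2'-naphthalene]-7'-carboxylate F2. Elimination of hydrogen iodide with DBU gives 13.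

Step 2 (enantioselective isopropenylation). The chiral complex may discriminate the faces of the tetrasubstituted enolate poorly, or proton transfer may lead to the extended enolate and to vinylation at the γ-carbon. The fallback sets out from 1 and returns at 4. The α'-lithium enolate of 1 is added to acetone to give 3-ethoxy-6-(2-hydroxypropan-2-yl)cyclohex-2-en-1-one F3. Acid-catalysed dehydration (TsOH cat., benzene, reflux) gives 3-ethoxy-6-(propan-2-ylidene)cyclohex-2-en-1-one F4. Deprotonation of the syn methyl group with LDA and deconjugative α-methylation of the dienolate with MeI gives racemic 3-ethoxy-6-methyl-6-(prop-1-en-2-yl)cyclohex-2-en-1-one F5. F5 is resolved by preparative chromatography on a chiral stationary phase to give 4.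

Step 15 (dehydrogenation). Enolisation towards the tertiary C7 may be slow, so that conversion stalls, or hydride may be lost from another allylic position and give over-oxidised or linearly conjugated products. The fallback sets out from 20 and returns at 21. Soft enolisation (TMSOTf, Et3N, CH2Cl2, 0 °C) gives the 2-silyloxy diene methyl (2S)-2-[(5R,8aR)-5-{[tert-butyl(dimethyl)silyl]oxy}-8a-methyl-8-methylidene-3-[(trimethylsilyl)oxy]-1,5,6,7,8,8a-hexahydronaphthalen-2-yl]propanoate F6. Saegusa–Ito oxidation with Pd(OAc)2 in MeCN (divalent palladium enolate, β-hydride elimination from C6) gives 21.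

**Further compounds**

F1 | step 7 | methyl 2-iodo-3-[(8R)-8-methyl-8-(prop-1-en-2-yl)-1,4-dioxaspiro[4.5]dec-6-en-7-yl]-3-oxopropanoate | COC(=O)C(I)C(=O)C1=CC2(OCCO2)CC[C@]1(C)C(C)=C
F2 | step 7 | methyl (4a'S)-5'-iodo-4a',5'-dimethyl-8'-oxo-3',4',4a',5',6',7'-hexahydro-8'H-spiro[1,3-dioxolane-2,2'-naphthalene]-7'-carboxylate | COC(=O)C1CC(C)(I)[C@@]2(C)CCC3(OCCO3)C=C2C1=O
F3 | step 2 | 3-ethoxy-6-(2-hydroxypropan-2-yl)cyclohex-2-en-1-one | CCOC1=CC(=O)C(CC1)C(C)(C)O
F4 | step 2 | 3-ethoxy-6-(propan-2-ylidene)cyclohex-2-en-1-one | CCOC1=CC(=O)C(=C(C)C)CC1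
F5 | step 2 | racemic 3-ethoxy-6-methyl-6-(prop-1-en-2-yl)cyclohex-2-en-1-one | CCOC1=CC(=O)C(C)(C(C)=C)CC1
F6 | step 15 | methyl (2S)-2-[(5R,8aR)-5-{[tert-butyl(dimethyl)silyl]oxy}-8a-methyl-8-methylidene-3-[(trimethylsilyl)oxy]-1,5,6,7,8,8a-hexahydronaphthalen-2-yl]propanoate | CC(C)(C)[Si](C)(C)O[C@@H]1CCC(=C)[C@@]2(C)CC([C@H](C)C(=O)OC)=C(O[Si](C)(C)C)C=C12
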